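**Retrosynthetic overview**
- The succinimide is closed last: a primary amide (from a nitrile) acylates itself on the acyl-oxazolidinone carbonyl and expels the auxiliary.
- The C12–C13 bond comes from an intermolecular Evans syn-aldol between a decalin keto-aldehyde and (R)-4-benzyl-3-(3-cyanopropanoyl)oxazolidin-2-one; this joins the two fragments and sets both side-chain stereocentres.
- The β,γ-unsaturated ketone is made by buffered oxidation of a 6-hydroxy-8(17)-ene. The methylene comes from Wittig reaction of an 8-ketone, and the 6-OH from enone epoxidation and SmI2 opening.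
- The trans-decalin (C5, C9, C10) is taken intact from (+)-sclareolide; the C2 chloride is put in first by site-selective C–H chlorination.
- Ring order: both carbocycles are bought; the only ring formed is the succinimide, at the end.

Assumption: positions are given in labdane numbering (C2 = CHCl, C6 = ketone carbon, C8 = methylene-bearing carbon, C9 carries C11–C12, C13–C16 = imide carbons); α is the face opposite the angular methyl.

**Step 1**
Reactants: 1 3,5-bis(trifluoromethyl)benzoyl chloride; 2 tert-butylamine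
Product: 3 N-tert-butyl-3,5-bis(trifluoromethyl)benzamide
Conditions: Et3N, CH2Cl2, 0 °C → rt
Reagents that add atoms: none
Why: Simple N-acylation of an amine by an acid chloride; no stereocentre is involved.

**Step 2**
Reactants: 3 N-tert-butyl-3,5-bis(trifluoromethyl)benzamide
Product: 4 N-tert-butyl-N-chloro-3,5-bis(trifluoromethyl)benzamide
Conditions: trichloroisocyanuric acid (0.4 equiv), CH2Cl2, rt, dark
Reagents that add atoms: trichloroisocyanuric acid, O=C1N(Cl)C(=O)N(Cl)C(=O)N1Cl
Why: Electrophilic N-chlorination of the secondary amide gives the stable N-chloroamide used as radical chlorinating agent.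

**Step 3**
Reactants: 5 (+)-sclareolide; 4 N-tert-butyl-N-chloro-3,5-bis(trifluoromethyl)benzamide
Product: 6 2α-chlorosclareolide (equatorial Cl, C2 S)
Conditions: 4 (1.2 equiv), Cs2CO3, PhH, 55 °C, visible light
Reagents that add atoms: none
Why: In this amidyl-radical chain C–H chlorination the bulky electrophilic amidyl radical abstracts H from the most accessible, electron-rich methylene (C2, remote from the lactone), and Cl is delivered to the equatorial α-face away from the two axial β-methyls, setting C2.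

**Step 4**
Reactants: 6 2α-chlorosclareolide
Product: 7 2α-chloro-8α-hydroxy-N-methoxy-N-methyl-13,14,15,16-tetranorlabdan-12-amide
Conditions: MeNH(OMe)·HCl, AlMe3, CH2Cl2, 0 °C → rt
Reagents that add atoms: N,O-dimethylhydroxylamine hydrochloride, CNOC.Cl
Why: Weinreb aminolysis of the lactone by the aluminium amide opens the ring without touching C8, C9 or the neopentyl-type C–Cl bond.

**Step 5**
Reactants: 7 hydroxy Weinreb amide
Product: 8 2α-chloro-N-methoxy-N-methyl-13,14,15,16-tetranorlabd-8(17)-en-12-amide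
Conditions: SOCl2, pyridine, CH2Cl2, −78 °C
Reagents that add atoms: none
Why: Low-temperature dehydration of the tertiary alcohol through its chlorosulfite (E2 at the C17 methyl) gives the exocyclic alkene selectively in this Weinreb amide series.

**Step 6**
Reactants: 8 exocyclic-alkene Weinreb amide
Product: 10 2α-chloro-13,14,15,16-tetranorlabd-8(17)-en-12-ol, via 2α-chloro-13,14,15,16-tetranorlabd-8(17)-en-12-al 9 (not isolated)
Conditions: DIBAL-H, THF, −78 °C; then MeOH, NaBH4, 0 °C
Reagents that add atoms: none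
Why: Hydride reduction of the Weinreb amide stops at the chelated hemiaminal (aldehyde on quench) and borohydride takes it to the alcohol, while the equatorial, doubly neopentyl chloride is inert to both.

**Step 7**
Reactants: 10 primary alcohol
Product: 11 12-O-tert-butyldimethylsilyl ether of 10
Conditions: TBSCl, imidazole, DMF, rt
Reagents that add atoms: tert-butyldimethylsilyl chloride, CC(C)(C)[Si](C)(C)Cl
Why: Standard silylation of an unhindered primary alcohol gives a group inert to all ring-B operations that follow.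

**Step 8**
Reactants: 11 TBS ether
Product: 13 12-(tert-butyldimethylsilyloxy)-2α-chloro-13,14,15,16,17-pentanorlabdan-8-one, via spiro-1,2,4-trioxolane (secondary ozonide, both C8 epimers) 12 (not isolated)
Conditions: O3, CH2Cl2, −78 °C; then PPh3, −78 °C → rt
Reagents that add atoms: ozone, [O-][O+]=O
Why: Ozonolysis (Criegee mechanism) of the only alkene gives the 8-ketone, and the C9 side chain stays in its favoured equatorial position.

**Step 9**
Reactants: 13 8-ketone
Product: 14 8-trimethylsilyloxy-Δ7 enol ether of 13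
Conditions: LDA, THF, −78 °C; then TMSCl
Reagents that add atoms: chlorotrimethylsilane, C[Si](C)(C)Cl
Why: Kinetic enolisation with LDA takes the proton from the less substituted α-CH2 (C7) rather than the hindered C9 methine, and O-silylation traps that enolate.

**Step 10**
Reactants: 14 silyl enol ether
Product: 15 12-(tert-butyldimethylsilyloxy)-2α-chloro-13,14,15,16,17-pentanorlabd-6-en-8-one
Conditions: Pd(OAc)2 (1.1 equiv), MeCN, rt
Reagents that add atoms: none
Why: Saegusa–Ito oxidation (C7 palladation, β-hydride elimination of H6) gives the Δ6-enone regiospecifically from the Δ7 enol ether.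

**Step 11**
Reactants: 15 enone
Product: 16 6α,7α-epoxy-12-(tert-butyldimethylsilyloxy)-2α-chloro-13,14,15,16,17-pentanorlabdan-8-one
Conditions: 30% H2O2, NaOH (cat.), MeOH, 0 °C
Reagents that add atoms: hydrogen peroxide, OO
Why: In this Weitz–Scheffer nucleophilic epoxidation hydroperoxide attacks C6 from the α-face, because the β-face is screened by the axial C10 and C4 methyls (this configuration is erased later).

**Step 12**
Reactants: 16 epoxy ketone
Product: 17 6α-hydroxy-12-(tert-butyldimethylsilyloxy)-2α-chloro-13,14,15,16,17-pentanorlabdan-8-one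
Conditions: SmI2 (2.5 equiv), THF/MeOH, −90 °C
Reagents that add atoms: none
Why: SmI2 reduction of the α,β-epoxy ketone (ketyl formation, Cα–O cleavage, protonation of the samarium enolate at C7) gives the β-hydroxy ketone with the C6–O bond and C9 untouched; alkyl chlorides are not reduced under these conditions.

**Step 13**
Reactants: 17 β-hydroxy ketone
Product: 18 6α-triethylsilyloxy-12-(tert-butyldimethylsilyloxy)-2α-chloro-13,14,15,16,17-pentanorlabdan-8-one
Conditions: TESOTf, 2,6-lutidine, CH2Cl2, −78 °C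
Reagents that add atoms: triethylsilyl trifluoromethanesulfonate, CC[Si](CC)(CC)OS(=O)(=O)C(F)(F)F
Why: Silylation with a silyl triflate and a weak base caps the hindered alcohol, so retro-aldol and β-elimination cannot occur in the olefination.

**Step 14**
Reactants: 18 β-silyloxy ketone
Product: 19 12-(tert-butyldimethylsilyloxy)-2α-chloro-6α-(triethylsilyloxy)-13,14,15,16-tetranorlabd-8(17)-ene
Conditions: Ph3PCH3Br, KOtBu, THF, 0 °C → rt
Reagents that add atoms: methyltriphenylphosphonium bromide, C[P+](c1ccccc1)(c1ccccc1)c1ccccc1.[Br-]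
Why: Wittig methylenation puts the exocyclic alkene in a fixed position, and C9 cannot be lost because its equatorial configuration is the thermodynamic one.

**Step 15**
Reactants: 19 bis-silyl ether
Product: 20 2α-chloro-13,14,15,16-tetranorlabd-8(17)-ene-6α,12-diol
Conditions: TBAF, THF, rt
Reagents that add atoms: none
Why: Fluoride cleaves both silyl ethers; nothing else in the molecule (alkene, inert chloride) responds to TBAF.

**Step 16**
Reactants: 20 diol
Product: 21 2α-chloro-6-oxo-13,14,15,16-tetranorlabd-8(17)-en-12-al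
Conditions: Dess–Martin periodinane (3 equiv), NaHCO3, CH2Cl2, 0 °C → rt
Reagents that add atoms: none
Why: Buffered Dess–Martin oxidation converts both alcohols under neutral conditions, so the β,γ-unsaturated ketone is not isomerised into conjugation and C5 stays trans-fused.

**Step 17**
Reactants: 22 3-cyanopropanoic acid; 23 (R)-4-benzyl-1,3-oxazolidin-2-one
Product: 25 (R)-4-benzyl-3-(3-cyanopropanoyl)-1,3-oxazolidin-2-one, via 3-cyanopropanoic pivalic anhydride 24 (not isolated)
Conditions: PivCl, Et3N, THF, −20 °C; then 23, LiCl, → rt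
Reagents that add atoms: none
Why: N-Acylation of the oxazolidinone through the mixed pivalic anhydride (LiCl activation) occurs at the unhindered cyanopropanoyl carbonyl.

**Step 18**
Reactants: 21 keto-aldehyde; 25 N-(3-cyanopropanoyl)oxazolidinone
Product: 28 (R)-4-benzyl-3-[(2R,3S)-2-(cyanomethyl)-3-hydroxy-4-(decalinyl)butanoyl]oxazolidin-2-one (C12 S, C13 R, syn), via (Z)-dibutylboron enolate of the acyl oxazolidinone 26 (not isolated), via dibutylboron aldolate 27 (not isolated)
Conditions: 25 (1.3 equiv), Bu2BOTf, iPr2NEt, CH2Cl2, −78 → 0 °C; then 21, −78 → 0 °C; pH 7 buffer, MeOH, H2O2, 0 °C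
Reagents that add atoms: none
Why: In this Evans syn-aldol the (Z)-boron enolate reacts through a Zimmerman–Traxler chair on the enolate face opposite the benzyl group of the (R)-auxiliary, giving the 12S,13R syn adduct; the aldehyde reacts far faster than the hindered C6 ketone.

**Step 19**
Reactants: 28 aldol adduct
Product: 29 12-O-tert-butyldimethylsilyl ether of 28
Conditions: TBSOTf, 2,6-lutidine, CH2Cl2, −78 → 0 °C
Reagents that add atoms: tert-butyldimethylsilyl trifluoromethanesulfonate, CC(C)(C)[Si](C)(C)OS(=O)(=O)C(F)(F)F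
Why: Silylation of the aldol hydroxyl prevents retro-aldol and stops the hydroxyl from adding to the nitrile in the next step.

**Step 20**
Reactants: 29 silylated nitrile
Product: 31 12-O-tert-butyldimethylsilyl haterumaimide G, via primary amide (4-amino-4-oxobutanoyl oxazolidinone) 30 (not isolated)
Conditions: [PtH(PMe2OH)(PMe2O)2H] (10 mol%), EtOH/H2O 4:1, 80 °C
Reagents that add atoms: water, O
Why: Neutral platinum-catalysed nitrile hydration gives the primary amide, which closes by 5-exo-trig N-acylation on the activated acyl-oxazolidinone carbonyl and expels the auxiliary; no base is present to epimerise C13 or move the alkene.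

**Step 21**
Reactants: 31 silyl-protected imide
Product: 32 haterumaimide G
Conditions: HF·pyridine, pyridine, THF, 0 °C → rt
Reagents that add atoms: none
Why: Buffered HF cleaves the secondary TBS ether without the basic conditions that would isomerise the β,γ-enone, open the imide or cause retro-aldol.

**Compound list**
1 | 3,5-bis(trifluoromethyl)benzoyl chloride | O=C(Cl)c1cc(cc(c1)C(F)(F)F)C(F)(F)F | starting material
2 | tert-butylamine | CC(C)(C)N | starting material
3 | N-tert-butyl-3,5-bis(trifluoromethyl)benzamide | CC(C)(C)NC(=O)c1cc(cc(c1)C(F)(F)F)C(F)(F)F | intermediate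
4 | N-tert-butyl-N-chloro-3,5-bis(trifluoromethyl)benzamide | CC(C)(C)N(Cl)C(=O)c1cc(cc(c1)C(F)(F)F)C(F)(F)F | intermediate
5 | (+)-sclareolide, (3aR,5aS,9aS,9bR)-3a,6,6,9a-tetramethyldecahydronaphtho[2,1-b]furan-2(1H)-one | C[C@@]12CC[C@H]3C(C)(C)CCC[C@]3(C)[C@H]1CC(=O)O2 | starting material
6 | 2α-chlorosclareolide (equatorial Cl, C2 S) | C[C@@]12CC[C@H]3C(C)(C)C[C@H](Cl)C[C@]3(C)[C@H]1CC(=O)O2 | intermediate
7 | 2α-chloro-8α-hydroxy-N-methoxy-N-methyl-13,14,15,16-tetranorlabdan-12-amide | C[C@@]1(O)CC[C@H]2C(C)(C)C[C@H](Cl)C[C@]2(C)[C@H]1CC(=O)N(C)OC | intermediate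
8 | 2α-chloro-N-methoxy-N-methyl-13,14,15,16-tetranorlabd-8(17)-en-12-amide | C=C1CC[C@H]2C(C)(C)C[C@H](Cl)C[C@]2(C)[C@H]1CC(=O)N(C)OC | intermediate
9 | 2α-chloro-13,14,15,16-tetranorlabd-8(17)-en-12-al | C=C1CC[C@H]2C(C)(C)C[C@H](Cl)C[C@]2(C)[C@H]1CC=O | intermediate
10 | 2α-chloro-13,14,15,16-tetranorlabd-8(17)-en-12-ol | C=C1CC[C@H]2C(C)(C)C[C@H](Cl)C[C@]2(C)[C@H]1CCO | intermediate
11 | 12-O-TBS ether of 10 | C=C1CC[C@H]2C(C)(C)C[C@H](Cl)C[C@]2(C)[C@H]1CCO[Si](C)(C)C(C)(C)C | intermediate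
12 | secondary ozonide of 11 (spiro-1,2,4-trioxolane at C8, both C8 epimers) | C1OOC2(O1)CC[C@H]3C(C)(C)C[C@H](Cl)C[C@]3(C)[C@H]2CCO[Si](C)(C)C(C)(C)C | intermediate
13 | 12-(TBS-oxy)-2α-chloro-13,14,15,16,17-pentanorlabdan-8-one (5α-H, 9α-H, 10β-Me) | O=C1CC[C@H]2C(C)(C)C[C@H](Cl)C[C@]2(C)[C@H]1CCO[Si](C)(C)C(C)(C)C | intermediate
14 | 8-trimethylsilyloxy-Δ7 enol ether of 13 | C[Si](C)(C)OC1=CC[C@H]2C(C)(C)C[C@H](Cl)C[C@]2(C)[C@H]1CCO[Si](C)(C)C(C)(C)C | intermediate
15 | 12-(TBS-oxy)-2α-chloro-13,14,15,16,17-pentanorlabd-6-en-8-one | O=C1C=C[C@H]2C(C)(C)C[C@H](Cl)C[C@]2(C)[C@H]1CCO[Si](C)(C)C(C)(C)C | intermediate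
16 | 6α,7α-epoxy-12-(TBS-oxy)-2α-chloro-13,14,15,16,17-pentanorlabdan-8-one | O=C1[C@@H]3O[C@@H]3[C@H]2C(C)(C)C[C@H](Cl)C[C@]2(C)[C@H]1CCO[Si](C)(C)C(C)(C)C | intermediate
17 | 6α-hydroxy-12-(TBS-oxy)-2α-chloro-13,14,15,16,17-pentanorlabdan-8-one | O=C1C[C@H](O)[C@H]2C(C)(C)C[C@H](Cl)C[C@]2(C)[C@H]1CCO[Si](C)(C)C(C)(C)C | intermediate
18 | 6α-(TES-oxy)-12-(TBS-oxy)-2α-chloro-13,14,15,16,17-pentanorlabdan-8-one | O=C1C[C@H](O[Si](CC)(CC)CC)[C@H]2C(C)(C)C[C@H](Cl)C[C@]2(C)[C@H]1CCO[Si](C)(C)C(C)(C)C | intermediate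
19 | 12-(TBS-oxy)-2α-chloro-6α-(TES-oxy)-13,14,15,16-tetranorlabd-8(17)-ene | C=C1C[C@H](O[Si](CC)(CC)CC)[C@H]2C(C)(C)C[C@H](Cl)C[C@]2(C)[C@H]1CCO[Si](C)(C)C(C)(C)C | intermediate
20 | 2α-chloro-13,14,15,16-tetranorlabd-8(17)-ene-6α,12-diol | C=C1C[C@H](O)[C@H]2C(C)(C)C[C@H](Cl)C[C@]2(C)[C@H]1CCO | intermediate
21 | 2α-chloro-6-oxo-13,14,15,16-tetranorlabd-8(17)-en-12-al | C=C1CC(=O)[C@H]2C(C)(C)C[C@H](Cl)C[C@]2(C)[C@H]1CC=O | intermediate
22 | 3-cyanopropanoic acid | N#CCCC(=O)O | starting material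
23 | (R)-4-benzyl-1,3-oxazolidin-2-one | O=C1N[C@H](Cc2ccccc2)CO1 | starting material
24 | 3-cyanopropanoic pivalic anhydride | N#CCCC(=O)OC(=O)C(C)(C)C | intermediate
25 | (R)-4-benzyl-3-(3-cyanopropanoyl)-1,3-oxazolidin-2-one | N#CCCC(=O)N1[C@H](Cc2ccccc2)COC1=O | intermediate
26 | (Z)-dibutylboron enolate of 25 | CCCCB(CCCC)O/C(=C\CC#N)N1[C@H](Cc2ccccc2)COC1=O | intermediate
27 | dibutylboron aldolate of 28 (12S,13R) | C=C1CC(=O)[C@H]2C(C)(C)C[C@H](Cl)C[C@]2(C)[C@H]1C[C@H](OB(CCCC)CCCC)[C@@H](CC#N)C(=O)N1[C@H](Cc2ccccc2)COC1=O | intermediate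
28 | syn-aldol adduct, (R)-4-benzyl-3-[(2R,3S)-2-(cyanomethyl)-3-hydroxy-4-(decalinyl)butanoyl]oxazolidin-2-one | C=C1CC(=O)[C@H]2C(C)(C)C[C@H](Cl)C[C@]2(C)[C@H]1C[C@H](O)[C@@H](CC#N)C(=O)N1[C@H](Cc2ccccc2)COC1=O | intermediate
29 | 12-O-TBS ether of 28 | C=C1CC(=O)[C@H]2C(C)(C)C[C@H](Cl)C[C@]2(C)[C@H]1C[C@H](O[Si](C)(C)C(C)(C)C)[C@@H](CC#N)C(=O)N1[C@H](Cc2ccccc2)COC1=O | intermediate
30 | primary amide from hydration of 29 | C=C1CC(=O)[C@H]2C(C)(C)C[C@H](Cl)C[C@]2(C)[C@H]1C[C@H](O[Si](C)(C)C(C)(C)C)[C@@H](CC(N)=O)C(=O)N1[C@H](Cc2ccccc2)COC1=O | intermediate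
31 | 12-O-TBS haterumaimide G | C=C1CC(=O)[C@H]2C(C)(C)C[C@H](Cl)C[C@]2(C)[C@H]1C[C@H](O[Si](C)(C)C(C)(C)C)[C@H]1CC(=O)NC1=O | intermediate
32 | haterumaimide G | C=C1CC(=O)[C@H]2C(C)(C)C[C@H](Cl)C[C@]2(C)[C@H]1C[C@H](O)[C@H]1CC(=O)NC1=O | target

**Totals**
Total step count: 21 (two of them make the chlorinating reagent, one makes the aldol donor).
Longest linear sequence: 20 steps (steps 1–16 and 18–21), running from acid chloride 1 through reagent 4 into the chlorination of sclareolide 5 in step 3 and on to 32. Step 17 is the only step off this line.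

**Three steps most likely to fail, with fallbacks**

Step 11 (nucleophilic epoxidation at the hindered C6). The fallback sets out from enone 15 and comes back at 17. Copper-catalysed conjugate borylation (CuCl, Xantphos, NaOtBu cat., B2pin2, MeOH, THF, rt) adds boron to C6 from the open α-face and gives the 6α-pinacolboryl ketone F1. Oxidation with NaBO3·4H2O in THF/H2O replaces boron by OH with retention and gives 17. This avoids both the peroxide attack and the SmI2 step.

Step 14 (Wittig on a β-silyloxy, α-branched ketone; risks are enolisation and β-elimination). The fallback sets out from 18 and comes back at 19. The weakly basic organocerium reagent from Me3SiCH2Li and CeCl3 (THF, −78 °C) adds to C8 from the α-face and gives the β-hydroxysilane F2; either C8 epimer serves. Peterson elimination with KH in THF (0 °C → rt) then gives 19.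

Step 20 (nitrile hydration and imide closure beside the isomerisable β,γ-enone). The fallback keeps C6 as an alcohol until the imide exists; it sets out from diol 20 and comes back at 31.
- TEMPO (cat.)/PhI(OAc)2 in CH2Cl2 oxidises only the primary alcohol and gives the 6α-hydroxy aldehyde F3.
- TESOTf/2,6-lutidine gives the 6α-triethylsilyloxy aldehyde F4.
- The same boron aldol with enolate 26 passes through the boron aldolate F5 to the syn-aldol adduct F6.
- TBSOTf/2,6-lutidine gives the 12-O-TBS ether F7.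
- Platinum-catalysed hydration gives the primary amide F8, which closes to the bis-silylated imide F9; catalytic DBU can be added here if closure is slow, since no enone is present.
- PPTS in MeOH/CH2Cl2 at 0 °C removes the more labile TES group and gives the 6α-hydroxy 12-O-TBS imide F10.
- Dess–Martin periodinane with NaHCO3 oxidises C6 and gives 31.

**Further compounds**
F1 | step 11 | 6α-(pinacolboryl)-12-(TBS-oxy)-2α-chloro-13,14,15,16,17-pentanorlabdan-8-one | O=C1C[C@H](B3OC(C)(C)C(C)(C)O3)[C@H]2C(C)(C)C[C@H](Cl)C[C@]2(C)[C@H]1CCO[Si](C)(C)C(C)(C)C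
F2 | step 14 | 8β-hydroxy-8α-(trimethylsilylmethyl) adduct of 18 | C[Si](C)(C)C[C@]1(O)C[C@H](O[Si](CC)(CC)CC)[C@H]2C(C)(C)C[C@H](Cl)C[C@]2(C)[C@H]1CCO[Si](C)(C)C(C)(C)C
F3 | step 20 | 2α-chloro-6α-hydroxy-13,14,15,16-tetranorlabd-8(17)-en-12-al | C=C1C[C@H](O)[C@H]2C(C)(C)C[C@H](Cl)C[C@]2(C)[C@H]1CC=O
F4 | step 20 | 2α-chloro-6α-(triethylsilyloxy)-13,14,15,16-tetranorlabd-8(17)-en-12-al | C=C1C[C@H](O[Si](CC)(CC)CC)[C@H]2C(C)(C)C[C@H](Cl)C[C@]2(C)[C@H]1CC=O
F5 | step 20 | dibutylboron aldolate of F6 | C=C1C[C@H](O[Si](CC)(CC)CC)[C@H]2C(C)(C)C[C@H](Cl)C[C@]2(C)[C@H]1C[C@H](OB(CCCC)CCCC)[C@@H](CC#N)C(=O)N1[C@H](Cc2ccccc2)COC1=O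
F6 | step 20 | 6α-TES syn-aldol adduct (12S,13R) | C=C1C[C@H](O[Si](CC)(CC)CC)[C@H]2C(C)(C)C[C@H](Cl)C[C@]2(C)[C@H]1C[C@H](O)[C@@H](CC#N)C(=O)N1[C@H](Cc2ccccc2)COC1=O
F7 | step 20 | 12-O-TBS ether of F6 | C=C1C[C@H](O[Si](CC)(CC)CC)[C@H]2C(C)(C)C[C@H](Cl)C[C@]2(C)[C@H]1C[C@H](O[Si](C)(C)C(C)(C)C)[C@@H](CC#N)C(=O)N1[C@H](Cc2ccccc2)COC1=O
F8 | step 20 | primary amide from hydration of F7 | C=C1C[C@H](O[Si](CC)(CC)CC)[C@H]2C(C)(C)C[C@H](Cl)C[C@]2(C)[C@H]1C[C@H](O[Si](C)(C)C(C)(C)C)[C@@H](CC(N)=O)C(=O)N1[C@H](Cc2ccccc2)COC1=O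
F9 | step 20 | 6α-TES, 12-O-TBS succinimide | C=C1C[C@H](O[Si](CC)(CC)CC)[C@H]2C(C)(C)C[C@H](Cl)C[C@]2(C)[C@H]1C[C@H](O[Si](C)(C)C(C)(C)C)[C@H]1CC(=O)NC1=O
F10 | step 20 | 6α-hydroxy 12-O-TBS succinimide | C=C1C[C@H](O)[C@H]2C(C)(C)C[C@H](Cl)C[C@]2(C)[C@H]1C[C@H](O[Si](C)(C)C(C)(C)C)[C@H]1CC(=O)NC1=O
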